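## The problem

Target 30 is a trans-fused bicyclo[5.3.0]decane (hydroazulene). A seven-membered ring (C1–C6 and C10) shares the C6–C10 bond with a five-membered ring (C6–C10). C10 is quaternary and carries a methyl group, C1 carries the acetoxy group, C2–C3 is an oxirane with a methyl group on C3, and C7 carries an (E,E)-dienyl chain (C11–C15) ending in a tertiary alcohol. These skeleton locants, not von Baeyer locants, are used in every name below.

Of the six stereocentres only C10 has no neighbour from which it could be derived. It must come from an enantioselective step and, being quaternary, cannot be corrected later.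

The other centres can be relayed from C10:
- H6 must be anti to the C10 methyl group.
- The C7 substituent is the more stable epimer on the cyclopentane and can be equilibrated while C11 is a ketone.
- The oxirane is syn to the C1 oxygen and can be delivered by it.
- The C1 oxygen must end anti to the C10 methyl group. Hydride reagents prefer to attack a C1 carbonyl from exactly that face, so an inversion has to be planned.

The hydrogens on C6 and C7 are trans, so no syn-hydrogenation of a C6=C7 olefin can set C7 directly.

The tertiary dienylic alcohol ionises in acid, the oxirane next to C1 does not tolerate acid or hot nucleophiles, and the acetate does not survive organometallic reagents. These groups fix the order of the last steps.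

The feature that opens the structure is that C10 stands between C1 and C6, both of which can be carbonyl carbons, while C7 carries a carbon (C11) that can be a methyl ketone. C1, C10 and C6 are then the dione unit of a 2,2-disubstituted cycloheptane-1,3-dione, and C9–C8–C7–C11 is a 4-oxopentyl arm on C10. C6–C7 is an aldol bond whose formation closes the five-membered ring and tells two enantiotopic carbonyls apart.

## Retrosynthesis

**Acetate and carbinol terminus.** The C1–O acyl bond of 30 is cut last, giving epoxy diol 28. The two C15–CH3 bonds are cut next, giving methyl ester 27 and methyllithium 18. The ester is preferred to an early carbinol because a free tertiary allylic alcohol would draw the vanadium catalyst to C13=C14 and would not survive the acidic or Lewis acidic steps before it. The acetate must follow the organolithium step. The forward reactions must add to the ester without opening the oxirane, and must acylate a secondary hydroxyl beside a tertiary one.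

**Oxirane and C1.** The two C–O bonds of the oxirane in 27 are cut to allylic alcohol 25, because a cis-epoxy alcohol is the signature of hydroxyl-directed epoxidation. 25 is traced through 4-nitrobenzoate 24 to its C1 epimer 22, and 22 to enone 21. Epoxidising 21 first and then reducing would set the oxirane oxygen against the C10 methyl group in the hydride step. Accepting the intrinsic hydride selectivity and inverting by displacement with acid 23 is the more predictable course. The cost is two steps.

**C3 methyl and C2=C3.** The C3–CH3 bond of 21 is cut. Conjugate addition of a methyl cuprate (from 18) to cycloheptenone 17, trapping with 19 as silyl enol ether 20, and re-oxidation return the double bond. 17 comes from saturated ketone 16 by dehydrogenation. Because C10 is quaternary, the C1 ketone can enolise only toward C2, so no regiochemical control is needed. A 1,2-addition with oxidative transposition would put the carbonyl on C3 and is therefore excluded.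

**Side chain.** The C11=C12 bond of 16 is cut to methyl ketone 14 and phosphonate 15. Cutting C12–C13 instead (coupling of an E-alkenyl iodide) would give secure geometry but needs an alkyne, a carbometallation and a protected C1, three to four steps more. Cutting C11=C12 uses the acetyl group that the aldol leaves on C7. The forward reaction must pick the methyl ketone over the neopentyl C1 ketone and give the 11E olefin.

**Ring fusion and C7.** Two hydrogens are removed from C6 and C7 of 14, which leads back to enone 10. A catalyst surface or a hydride reagent would approach C6=C7 from the face of the C10 methyl group, because the other face is roofed by C1–C2 of the seven-membered ring. That would give the cis fusion. The hydrogens are therefore delivered by a hydroxyl group on the correct face: 10 is reduced to diol 11 with reagent control at C11, and the C11 hydroxyl steers hydrogen to give 12. Oxidation gives 13 and base equilibrates C7 to 14. The C11 carbinol is a sacrificial relay.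

**Key disconnection.** The C6=C7 bond of 10 is cut by a retro-aldol condensation to the achiral triketone 8 (through ketol 9). One ring, one C–C bond and the quaternary stereocentre are exchanged for a symmetric dione. All ten ring carbons, the C10 methyl group and C11/C12 are already present in 8. The forward reaction must choose between two enantiotopic carbonyls and close only the five-membered ring.

**Triketone.** The C7–C8 bond region of 8 is cut by cross-metathesis logic to allyl dione 5 and methyl vinyl ketone 6 (through enone 7). The C10–C9 bond of 5 is cut to 2-methyl dione 3 and allyl acetate 4. The C10–CH3 bond of 3 is cut to cycloheptane-1,3-dione 1 and iodomethane 2. Palladium-mediated allylation is chosen over direct alkylation with a 5-halopentan-2-one, which would mainly O-alkylate a 2-substituted 1,3-dione.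

## Roads not taken

**Alternative 1:** The seven-membered ring is opened at C3–C4. Precursor A2 is a cyclopentane that already holds the quaternary C10, a vinyl group on C6 and a silyloxy group on C7. On C10 it carries the chain C1(OSiEt3)–C2H=C3(CH3)I with a (Z)-iodoalkene. In the forward step 9-BBN hydroborates the vinyl group (boron on C4). Pd(dppf)Cl2 (a divalent palladium precatalyst; zerovalent palladium turns over) then joins the alkylborane to the alkenyl iodide and gives A1.
- Merits: A1 arrives with the C2=C3 bond, its methyl group and the C1 oxygen in their final places. C1 is set before the ring exists, and the trans fusion is a property of the cyclopentane. On these points it is better than the chosen plan, which must build the enone (steps 9–11), invert C1 (steps 12–14) and relay the ring fusion through a sacrificial carbinol (steps 5–7).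
- Weak points: the whole stereochemical load moves into A2. Its four contiguous centres (C1, C10, C6, C7), one quaternary and one exocyclic, must be assembled without a ring to relay them. The iodoalkene sits beside a neopentyl carbinol. Closure of a seven-membered ring by an sp3–sp2 coupling competes with protodeboronation and β-hydride loss. C7 arrives as oxygen, so the C7–C11 bond still has to be made at a hindered secondary centre with stereocontrol.
- Comparison: the chosen plan sets against it a four-step, catalytic entry to the complete bicyclic frame with the side-chain carbon already on C7 and one enantio-determining event.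

**Alternative 2:** The five-membered ring is opened at C9–C10. Precursor A4 is a cycloheptane with the C1 silyl ether, a tertiary C10–H bearing the methyl group, and on C6 an arm ending in a diazoketone. Rh2(OAc)4 (divalent rhodium) forms the carbenoid at C9, which inserts into the C10–H bond and gives cyclopentanone A3.
- Merits: insertion proceeds with retention, so the quaternary centre, the trans fusion and the C1 configuration are all carried in from A4. Closure of a five-membered ring is the favoured insertion mode.
- Weak points: A4 needs three contiguous centres on a flexible seven-membered ring plus C7, which is harder to build than the bicycle itself. The C5 methylene offers a second five-ring insertion site. The targeted C10–H is β to the C1 oxygen and therefore deactivated, as well as hindered. Afterwards the C8 ketone of A3 must be removed and the isopropenyl group homologated at its terminal carbon to the dienol, several steps on a 1,1-disubstituted olefin.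
- Comparison: it is better than the chosen plan in that C1 and the ring fusion need no later correction. The chosen plan answers with a ring-forming step that has no competing C–H site or diazo intermediate, and with far fewer steps before and after.

**Alternative 3:** The C1–C10 bond is cut together with the implied C3–C5 bond of a cyclopropane. Precursor A6 is a cis-1,2-dialkenylcyclopropane with an (E)-alkenylboronate arm on C3 and a 2-methylcyclopentenyl arm on C5. On warming, the boat Cope rearrangement forms C1–C10, breaks C3–C5 and gives cyclohepta-1,4-diene A5.
- Merits: this is the most convergent of the three. One stereospecific step makes the ring, the quaternary centre and C1 in the right relative sense (boron anti to the C10 methyl). C2=C3 with its methyl is in place. Oxidation of the allylboronate with retention would give the C1 alcohol on the correct face with no inversion. For C1 it is more direct than the chosen plan.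
- Weak points: the cyclopentenyl terminus places its methyl group in the inward position of the boat, against the cyclopropane methylene. That is the substitution pattern that most retards this rearrangement. At the temperatures then needed, the allylboronate can undergo 1,3-boryl shift and the cyclopropane can lose its cis geometry. A6 needs an enantioselective synthesis of a cyclopropane with a fully substituted carbon, matched to the separate C7 centre. The C5=C6 bond left in A5 still poses the ring-fusion reduction, now with a second trisubstituted olefin present.
- Comparison: the chosen plan sets against it a three-step precursor, a key step with close precedent and no thermally fragile intermediate.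

Key step: step 4

Assumption: in step 4 the amino acid is used as the enantiomer that selects the carbonyl leading to (10S)-10.
Assumption: centres that are made only to be destroyed (C6/C7 of 9, C1 of 11 and 12, C3 of 20) are drawn in the expected configuration; their epimers would converge on the same later compounds.

## Route

Step 1
Reactants: 1 cycloheptane-1,3-dione; 2 iodomethane
Product: 3 2-methylcycloheptane-1,3-dione
Conditions: MeI (1.1 equiv), K2CO3, acetone, 55 °C
Reagents that add atoms: iodomethane 2, CI
Why: C-Alkylation of the stabilised 1,3-dione enolate with a small electrophile; one equivalent of MeI should limit dimethylation and O-methylation, and 3 is separable from both through its acidity.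

Step 2
Reactants: 3 2-methylcycloheptane-1,3-dione; 4 allyl acetate
Product: 5 2-allyl-2-methylcycloheptane-1,3-dione
Conditions: allyl acetate, Pd(PPh3)4 (2 mol %), DBU, toluene, 80 °C
Reagents that add atoms: allyl acetate 4, C=CCOC(C)=O
Why: Tsuji–Trost allylation: zerovalent palladium ionises allyl acetate to the π-allyl complex, which the soft dione enolate attacks at carbon, so the quaternary carbon forms without the O-alkylation typical of 2-substituted 1,3-diones; 5 is achiral.

Step 3
Reactants: 5 2-allyl-2-methylcycloheptane-1,3-dione; 6 methyl vinyl ketone
Product: 8 2-methyl-2-(4-oxopentyl)cycloheptane-1,3-dione, via cross-metathesis enone 7 (not isolated)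
Conditions: 6 (3 equiv), second-generation Grubbs catalyst RuCl2(=CHPh)(PCy3)(H2IMes) (3 mol %), CH2Cl2, 40 °C; then solvent to EtOAc, palladium on carbon (Pd/C), H2 (1 atm), rt
Reagents that add atoms: methyl vinyl ketone 6, CC(=O)C=C
Why: Olefin cross-metathesis of a terminal alkene with an electron-poor enone partner is selective for the E cross product with loss of ethene; hydrogenation over palladium in the same flask saturates only the conjugated C=C and gives the 1,6-relationship of side-chain and ring carbonyls that the aldol needs.

Step 4
Reactants: 8 2-methyl-2-(4-oxopentyl)cycloheptane-1,3-dione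
Product: 10 (10S)-7-acetyl-10-methylbicyclo[5.3.0]dec-6-en-1-one, via aldol ketol 9 (not isolated)
Conditions: phenylalanine (1.0 equiv, the enantiomer that gives the 10S enone), (+)-10-camphorsulfonic acid (0.5 equiv), DMF, 30 → 70 °C
Reagents that add atoms: none
Why: The primary amino acid condenses with the least hindered carbonyl, the side-chain methyl ketone, and the iminium ion tautomerises to the enamine toward C7; the carboxylic acid of the catalyst hydrogen-bonds to one of the two enantiotopic ring carbonyls and C7 adds to it, after which hydrolysis and acid-promoted loss of water from ketol 9 give the conjugated, tetrasubstituted C6=C7 enone. The closest known reaction type is the Hajos–Parrish–Eder–Sauer–Wiechert aldol condensation of 2,2-disubstituted cyclic 1,3-diones, moved here from the six-ring enolendo mode to the five-ring enolexo mode on a seven-membered dione. The cyclopentene closes by a 5-(enolexo)-exo-trig aldolisation. The only stereocentre that survives, C10, is set by the carbonyl the catalyst selects (catalyst control in the hydrogen-bonded enamine transition state); the C6 and C7 centres of 9 vanish on dehydration. The step needs ring-size selectivity, enantiotopic-group selectivity and freedom from ring cleavage: the 1,6-spacing means that every other enamine or enol (the terminal methyl, or C2/C5 attacking the side-chain ketone) could only close a seven-membered ring, the quaternary C10 has no α-hydrogen and so cannot be lost by enolisation, and the weakly acidic, non-nucleophilic medium avoids the retro-Claisen opening that hydroxide would cause.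

Step 5
Reactants: 10 (10S)-7-acetyl-10-methylbicyclo[5.3.0]dec-6-en-1-one
Product: 11 (1R,10S)-7-[(1R)-1-hydroxyethyl]-10-methylbicyclo[5.3.0]dec-6-en-1-ol
Conditions: (S)-2-methyl-CBS-oxazaborolidine (20 mol %), BH3·SMe2 (2.5 equiv), THF, −20 → 0 °C; MeOH quench
Reagents that add atoms: none
Why: Corey–Bakshi–Shibata reduction: the ketone binds the oxazaborolidine boron anti to its larger substituent and takes hydride from the coordinated borane, so the acetyl group (cyclopentenyl large, methyl small) should give the (11R) carbinol under catalyst control; the C1 ketone is reduced as well (1R expected from the same catalyst sense), which is harmless because C1 is reoxidised in step 7.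

Step 6
Reactants: 11 (1R,10S)-7-[(1R)-1-hydroxyethyl]-10-methylbicyclo[5.3.0]dec-6-en-1-ol
Product: 12 (1R,6S,7S,10S)-7-[(1R)-1-hydroxyethyl]-10-methylbicyclo[5.3.0]decan-1-ol
Conditions: [Ir(cod)(PCy3)(py)]PF6 (10 mol %), H2 (1 atm), CH2Cl2, 0 °C → rt
Reagents that add atoms: none
Why: Hydroxyl-directed homogeneous hydrogenation: 1,3-allylic strain holds the C11–H in the olefin plane toward C5, which places the (11R) hydroxyl on the face opposite the C10 methyl group; iridium bound there (a 1R hydroxyl lies over the same face) delivers both hydrogens to that face, setting H6 anti to the methyl group (trans fusion, 6S) and, for the moment, C7 as 7S.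

Step 7
Reactants: 12 (1R,6S,7S,10S)-7-[(1R)-1-hydroxyethyl]-10-methylbicyclo[5.3.0]decan-1-ol
Product: 14 (6S,7R,10S)-7-acetyl-10-methylbicyclo[5.3.0]decan-1-one, via C7-epimeric diketone 13 (not isolated)
Conditions: Dess–Martin periodinane (3 equiv), NaHCO3, CH2Cl2, rt; aqueous work-up; crude in MeOH, K2CO3, rt
Reagents that add atoms: none
Why: Dess–Martin oxidation returns both carbinols to ketones without touching C7; mild carbonate then equilibrates C7 through the acetyl enolate to the more stable epimer with the acetyl group trans to C5 on the cyclopentane (7R), while C6 and C10 have no acidifying carbonyl next to a hydrogen and cannot change.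

Step 8
Reactants: 14 (6S,7R,10S)-7-acetyl-10-methylbicyclo[5.3.0]decan-1-one; 15 trimethyl 4-phosphonocrotonate
Product: 16 methyl (2E,4E)-5-[(6S,7R,10S)-10-methyl-1-oxobicyclo[5.3.0]dec-7-yl]hexa-2,4-dienoate
Conditions: 15 (1.5 equiv), LiN(SiMe3)2 (1.5 equiv), THF, −78 °C → rt
Reagents that add atoms: trimethyl 4-phosphonocrotonate 15, COC(=O)/C=C/CP(=O)(OC)OC
Why: Vinylogous Horner–Wadsworth–Emmons olefination: the phosphonate-stabilised allyl anion adds through its α-carbon to the methyl ketone, the neopentyl C1 ketone being too hindered for addition; reversible addition and syn-elimination place the ester chain trans to the bulky C7 substituent (11E), and the 13E bond comes in with the reagent.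

Step 9
Reactants: 16 methyl (2E,4E)-5-[(6S,7R,10S)-10-methyl-1-oxobicyclo[5.3.0]dec-7-yl]hexa-2,4-dienoate
Product: 17 methyl (2E,4E)-5-[(6S,7R,10S)-10-methyl-1-oxobicyclo[5.3.0]dec-2-en-7-yl]hexa-2,4-dienoate
Conditions: IBX (1.5–2 equiv), DMSO/fluorobenzene, 65–70 °C
Reagents that add atoms: none
Why: IBX dehydrogenation of a ketone, a reaction type established on cycloheptanone itself: the enol, possible only toward C2 because C10 is quaternary, is oxidised through an iodine-bound enolate with loss of a C3 hydrogen to give the cyclohept-2-enone; the dienoate is inert.

Step 10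
Reactants: 17 methyl (2E,4E)-5-[(6S,7R,10S)-10-methyl-1-oxobicyclo[5.3.0]dec-2-en-7-yl]hexa-2,4-dienoate; 18 methyllithium; 19 chlorotrimethylsilane
Product: 20 methyl (2E,4E)-5-[(3R,6S,7R,10S)-3,10-dimethyl-1-(trimethylsilyloxy)bicyclo[5.3.0]dec-1-en-7-yl]hexa-2,4-dienoate
Conditions: MeLi (2.4 equiv), CuI (1.2 equiv), Et2O, 0 °C; then 17, TMSCl (2 equiv), THF, −78 °C; Et3N, cold NaHCO3 work-up
Reagents that add atoms: lithium dimethylcuprate, [Li+].C[Cu-]C (made from methyllithium 18, [Li]C, and CuI); chlorotrimethylsilane 19, C[Si](C)(C)Cl
Why: Conjugate addition of the Gilman cuprate, accelerated and trapped by TMSCl, puts the methyl group on C3 and fixes the enolate as its silyl ether; the disubstituted ring enone reacts far faster than the dienoate, whose δ-carbon is fully substituted; the new C3 centre (addition anti to the axial C10 methyl expected) is erased in step 11.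

Step 11
Reactants: 20 methyl (2E,4E)-5-[(3R,6S,7R,10S)-3,10-dimethyl-1-(trimethylsilyloxy)bicyclo[5.3.0]dec-1-en-7-yl]hexa-2,4-dienoate
Product: 21 methyl (2E,4E)-5-[(6S,7R,10S)-3,10-dimethyl-1-oxobicyclo[5.3.0]dec-2-en-7-yl]hexa-2,4-dienoate
Conditions: Pd(OAc)2 (1.05 equiv), MeCN, rt
Reagents that add atoms: none
Why: Ito–Saegusa oxidation: the silyl enol ether gives the palladium enolate, and β-hydride elimination of the single C3 hydrogen restores the C2=C3 bond, now carrying the methyl group, as divalent palladium is reduced to zerovalent palladium.

Step 12
Reactants: 21 methyl (2E,4E)-5-[(6S,7R,10S)-3,10-dimethyl-1-oxobicyclo[5.3.0]dec-2-en-7-yl]hexa-2,4-dienoate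
Product: 22 methyl (2E,4E)-5-[(1S,6S,7R,10S)-1-hydroxy-3,10-dimethylbicyclo[5.3.0]dec-2-en-7-yl]hexa-2,4-dienoate
Conditions: NaBH4, CeCl3·7H2O, MeOH, −40 °C
Reagents that add atoms: none
Why: Luche reduction gives clean 1,2-addition to the β,β-disubstituted enone and leaves the ester alone; in the only conformer the trans fusion allows, the C10 methyl group is axial next to the carbonyl, so hydride should enter from the other face and give the alcohol syn to that methyl group (1S), the epimer of what the target needs.

Step 13
Reactants: 22 methyl (2E,4E)-5-[(1S,6S,7R,10S)-1-hydroxy-3,10-dimethylbicyclo[5.3.0]dec-2-en-7-yl]hexa-2,4-dienoate; 23 4-nitrobenzoic acid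
Product: 24 (1R,6S,7R,10S)-7-[(2E,4E)-6-methoxy-6-oxohexa-2,4-dien-2-yl]-3,10-dimethylbicyclo[5.3.0]dec-2-en-1-yl 4-nitrobenzoate
Conditions: 4-nitrobenzoic acid, PPh3, DIAD, THF, 0 °C → rt
Reagents that add atoms: 4-nitrobenzoic acid 23, OC(=O)c1ccc(cc1)[N+](=O)[O-]
Why: Mitsunobu esterification: the alkoxyphosphonium ion of the allylic alcohol is displaced by carboxylate with inversion, which puts the C1 oxygen anti to the C10 methyl group (1R); the acidic 4-nitrobenzoic acid is the partner of choice for hindered carbinols, and SN2′ attack is disfavoured because C3 is fully substituted.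

Step 14
Reactants: 24 (1R,6S,7R,10S)-7-[(2E,4E)-6-methoxy-6-oxohexa-2,4-dien-2-yl]-3,10-dimethylbicyclo[5.3.0]dec-2-en-1-yl 4-nitrobenzoate
Product: 25 methyl (2E,4E)-5-[(1R,6S,7R,10S)-1-hydroxy-3,10-dimethylbicyclo[5.3.0]dec-2-en-7-yl]hexa-2,4-dienoate
Conditions: K2CO3, MeOH, rt
Reagents that add atoms: none
Why: Methanolysis of the activated aryl ester frees the allylic alcohol without change at C1; the methyl dienoate only exchanges with the solvent.

Step 15
Reactants: 25 methyl (2E,4E)-5-[(1R,6S,7R,10S)-1-hydroxy-3,10-dimethylbicyclo[5.3.0]dec-2-en-7-yl]hexa-2,4-dienoate; 26 tert-butyl hydroperoxide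
Product: 27 methyl (2E,4E)-5-[(1S,2S,3R,6S,7R,10S)-2,3-epoxy-1-hydroxy-3,10-dimethylbicyclo[5.3.0]dec-7-yl]hexa-2,4-dienoate
Conditions: VO(acac)2 (5 mol %), t-BuOOH (1.5 equiv), CH2Cl2, 0 °C → rt
Reagents that add atoms: tert-butyl hydroperoxide 26, CC(C)(C)OO
Why: Hydroxyl-directed epoxidation: the vanadium alkoxide–peroxide complex delivers oxygen to the olefin face that carries the allylic hydroxyl, giving the cis-epoxy alcohol (2S,3R) as is usual for cyclohept-2-enols; the electron-poor dienoate has no hydroxyl near it and is not attacked.

Step 16
Reactants: 27 methyl (2E,4E)-5-[(1S,2S,3R,6S,7R,10S)-2,3-epoxy-1-hydroxy-3,10-dimethylbicyclo[5.3.0]dec-7-yl]hexa-2,4-dienoate; 18 methyllithium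
Product: 28 (3E,5E)-6-[(1S,2S,3R,6S,7R,10S)-2,3-epoxy-1-hydroxy-3,10-dimethylbicyclo[5.3.0]dec-7-yl]-2-methylhepta-3,5-dien-2-ol
Conditions: MeLi (4 equiv), THF, −78 °C; aq. NH4Cl
Reagents that add atoms: methyllithium 18, [Li]C
Why: Double addition of methyllithium to the methyl ester (one further equivalent is consumed by the hydroxyl) builds the tertiary carbinol C15; at −78 °C the trisubstituted oxirane should not be opened, and the cis arrangement of alkoxide and oxirane rules out Payne-type migration.

Step 17
Reactants: 28 (3E,5E)-6-[(1S,2S,3R,6S,7R,10S)-2,3-epoxy-1-hydroxy-3,10-dimethylbicyclo[5.3.0]dec-7-yl]-2-methylhepta-3,5-dien-2-ol; 29 acetic anhydride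
Product: 30 (1S,2S,3R,6S,7R,10S)-2,3-epoxy-7-[(2E,4E)-6-hydroxy-6-methylhepta-2,4-dien-2-yl]-3,10-dimethylbicyclo[5.3.0]dec-1-yl acetate
Conditions: Ac2O, pyridine, DMAP (cat.), CH2Cl2, 0 °C → rt
Reagents that add atoms: acetic anhydride 29, CC(=O)OC(C)=O
Why: Acylation of the secondary hydroxyl under nucleophilic catalysis; the tertiary allylic alcohol is acylated far more slowly, so the monoacetate should result when the reaction is stopped at consumption of 28, and the basic medium spares the oxirane and the dienylic carbinol.

## Compound list

Ring locants in the names follow the skeleton numbering of the first section.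

1 | cycloheptane-1,3-dione | O=C1CCCCC(=O)C1 | starting material
2 | iodomethane | CI | starting material
3 | 2-methylcycloheptane-1,3-dione | CC1C(=O)CCCCC1=O | intermediate
4 | allyl acetate | C=CCOC(C)=O | starting material
5 | 2-allyl-2-methylcycloheptane-1,3-dione | C=CCC1(C)C(=O)CCCCC1=O | intermediate
6 | methyl vinyl ketone (but-3-en-2-one) | CC(=O)C=C | starting material
7 | 2-methyl-2-[(2E)-4-oxopent-2-en-1-yl]cycloheptane-1,3-dione | CC(=O)/C=C/CC1(C)C(=O)CCCCC1=O | intermediate
8 | 2-methyl-2-(4-oxopentyl)cycloheptane-1,3-dione | CC(=O)CCCC1(C)C(=O)CCCCC1=O | intermediate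
9 | (10S)-7-acetyl-6-hydroxy-10-methylbicyclo[5.3.0]decan-1-one (C6 and C7 not defined, both lost on dehydration) | O=C1CCCCC2(O)C(C(C)=O)CC[C@]12C | intermediate
10 | (10S)-7-acetyl-10-methylbicyclo[5.3.0]dec-6-en-1-one | O=C1CCCCC2=C(C(C)=O)CC[C@]12C | intermediate
11 | (1R,10S)-7-[(1R)-1-hydroxyethyl]-10-methylbicyclo[5.3.0]dec-6-en-1-ol | O[C@@H]1CCCCC2=C([C@@H](C)O)CC[C@]12C | intermediate
12 | (1R,6S,7S,10S)-7-[(1R)-1-hydroxyethyl]-10-methylbicyclo[5.3.0]decan-1-ol | O[C@@H]1CCCC[C@H]2[C@@H]([C@@H](C)O)CC[C@]12C | intermediate
13 | (6S,7S,10S)-7-acetyl-10-methylbicyclo[5.3.0]decan-1-one | O=C1CCCC[C@H]2[C@@H](C(C)=O)CC[C@]12C | intermediate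
14 | (6S,7R,10S)-7-acetyl-10-methylbicyclo[5.3.0]decan-1-one | O=C1CCCC[C@H]2[C@H](C(C)=O)CC[C@]12C | intermediate
15 | trimethyl 4-phosphonocrotonate, methyl (2E)-4-(dimethoxyphosphoryl)but-2-enoate | COC(=O)/C=C/CP(=O)(OC)OC | starting material
16 | methyl (2E,4E)-5-[(6S,7R,10S)-10-methyl-1-oxobicyclo[5.3.0]dec-7-yl]hexa-2,4-dienoate | O=C1CCCC[C@H]2[C@H](/C(C)=C/C=C/C(=O)OC)CC[C@]12C | intermediate
17 | methyl (2E,4E)-5-[(6S,7R,10S)-10-methyl-1-oxobicyclo[5.3.0]dec-2-en-7-yl]hexa-2,4-dienoate | O=C1C=CCC[C@H]2[C@H](/C(C)=C/C=C/C(=O)OC)CC[C@]12C | intermediate
18 | methyllithium | [Li]C | starting material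
19 | chlorotrimethylsilane | C[Si](C)(C)Cl | starting material
20 | methyl (2E,4E)-5-[(3R,6S,7R,10S)-3,10-dimethyl-1-(trimethylsilyloxy)bicyclo[5.3.0]dec-1-en-7-yl]hexa-2,4-dienoate | C[Si](C)(C)OC1=C[C@H](C)CC[C@H]2[C@H](/C(C)=C/C=C/C(=O)OC)CC[C@]12C | intermediate
21 | methyl (2E,4E)-5-[(6S,7R,10S)-3,10-dimethyl-1-oxobicyclo[5.3.0]dec-2-en-7-yl]hexa-2,4-dienoate | O=C1C=C(C)CC[C@H]2[C@H](/C(C)=C/C=C/C(=O)OC)CC[C@]12C | intermediate
22 | methyl (2E,4E)-5-[(1S,6S,7R,10S)-1-hydroxy-3,10-dimethylbicyclo[5.3.0]dec-2-en-7-yl]hexa-2,4-dienoate | O[C@H]1C=C(C)CC[C@H]2[C@H](/C(C)=C/C=C/C(=O)OC)CC[C@]12C | intermediate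
23 | 4-nitrobenzoic acid | OC(=O)c1ccc(cc1)[N+](=O)[O-] | starting material
24 | (1R,6S,7R,10S)-7-[(2E,4E)-6-methoxy-6-oxohexa-2,4-dien-2-yl]-3,10-dimethylbicyclo[5.3.0]dec-2-en-1-yl 4-nitrobenzoate | O=C(O[C@@H]1C=C(C)CC[C@H]2[C@H](/C(C)=C/C=C/C(=O)OC)CC[C@]12C)c1ccc(cc1)[N+](=O)[O-] | intermediate
25 | methyl (2E,4E)-5-[(1R,6S,7R,10S)-1-hydroxy-3,10-dimethylbicyclo[5.3.0]dec-2-en-7-yl]hexa-2,4-dienoate | O[C@@H]1C=C(C)CC[C@H]2[C@H](/C(C)=C/C=C/C(=O)OC)CC[C@]12C | intermediate
26 | tert-butyl hydroperoxide | CC(C)(C)OO | starting material
27 | methyl (2E,4E)-5-[(1S,2S,3R,6S,7R,10S)-2,3-epoxy-1-hydroxy-3,10-dimethylbicyclo[5.3.0]dec-7-yl]hexa-2,4-dienoate | O[C@@H]1[C@@H]2O[C@]2(C)CC[C@H]2[C@H](/C(C)=C/C=C/C(=O)OC)CC[C@]12C | intermediate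
28 | (3E,5E)-6-[(1S,2S,3R,6S,7R,10S)-2,3-epoxy-1-hydroxy-3,10-dimethylbicyclo[5.3.0]dec-7-yl]-2-methylhepta-3,5-dien-2-ol | O[C@@H]1[C@@H]2O[C@]2(C)CC[C@H]2[C@H](/C(C)=C/C=C/C(C)(C)O)CC[C@]12C | intermediate
29 | acetic anhydride | CC(=O)OC(C)=O | starting material
30 | (1S,2S,3R,6S,7R,10S)-2,3-epoxy-7-[(2E,4E)-6-hydroxy-6-methylhepta-2,4-dien-2-yl]-3,10-dimethylbicyclo[5.3.0]dec-1-yl acetate | CC(=O)O[C@@H]1[C@@H]2O[C@]2(C)CC[C@H]2[C@H](/C(C)=C/C=C/C(C)(C)O)CC[C@]12C | target

## Step count and least certain steps

Total: 17 steps. Longest linear sequence: 17 steps, all from cycloheptane-1,3-dione 1.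

**Step 4 (key step).** The most likely failure is weak discrimination between the two enantiotopic carbonyls at the temperature needed for dehydration. The enolexo transition state on a flexible seven-membered dione is less rigid than the classical six-ring case, and a slow enamine step would also give time for ring cleavage of the dione. The fallback separates bond formation from dehydration. Starting from 8, the amino-acid-catalysed aldol addition is run at room temperature and stopped at ketol 9, which is isolated and enriched by crystallisation. A separate acid-catalysed dehydration (TsOH, toluene, 80 °C) then returns to the route at 10.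

**Step 6.** Hydrogen uptake at the tetrasubstituted olefin may be slow on the crowded face, and facial control is lost if the C11 hydroxyl binds iridium poorly or if redox isomerisation of the allylic alcohol intervenes. The fallback replaces metal delivery by electron transfer and sets out from 10. NaBH4 in EtOH at −20 °C reduces only the saturated C1 ketone and gives the (1S,10S) hydroxy enone F1. Reduction with Li in NH3 (THF, t-BuOH, −78 °C) protonates C6 of the enone dianion toward the trans-fused arrangement, and C7 settles on quench, giving the (1S,6S,7R,10S) hydroxy ketone F2. Dess–Martin oxidation of F2 returns to the route at 14.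

**Step 8.** Geometric control at the new trisubstituted C11=C12 bond may be incomplete, and the ambident phosphonate anion may react through its γ-carbon. The fallback builds the chain two carbons at a time from 14. Olefination with trimethyl phosphonoacetate and NaH gives the keto (E)-enoate F3, whose isomers separate readily. i-Bu2AlH reduces ester and ketone to the diol F4, and MnO2 oxidises only the allylic alcohol to the hydroxy enal F5. The stabilised ylide Ph3P=CHCO2Me adds the second E olefin to give the hydroxy dienoate F6, and Dess–Martin oxidation of F6 returns to the route at 16.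

**Step 13 (with the facial assumption of step 12).** The activated allylic alcohol may eliminate to a ring diene, or ionise with loss of stereochemical integrity, before the hindered displacement occurs. If step 12 happens to deliver 25 directly, steps 13 and 14 are simply omitted. The fallback changes the order of events and sets out from 21. Nucleophilic epoxidation (t-BuOOH, DBU, CH2Cl2) on the face anti to the axial C10 methyl group gives the epoxy ketone F7. Reduction with NaBH4 and CeCl3·7H2O, with hydride entering anti to the oxirane oxygen, returns to the route at 27.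

**Step 16.** The organolithium may open or rearrange the oxirane, or add in conjugate fashion to the dienoate, in competition with double addition to the ester. The fallback moves the methyl addition before the epoxidation and sets out from 25. MeLi at −78 °C gives the diol F8. Its vanadium-catalysed epoxidation relies on the secondary ring alkoxide and its trisubstituted olefin reacting faster than the hindered tertiary dienylic alcohol, and returns to the route at 28.

## Further compounds

F0 | step 4 | none | none
F1 | step 6 | (1S,10S)-7-acetyl-10-methylbicyclo[5.3.0]dec-6-en-1-ol | O[C@H]1CCCCC2=C(C(C)=O)CC[C@]12C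
F2 | step 6 | (1S,6S,7R,10S)-7-acetyl-10-methylbicyclo[5.3.0]decan-1-ol | O[C@H]1CCCC[C@H]2[C@H](C(C)=O)CC[C@]12C
F3 | step 8 | methyl (2E)-3-[(6S,7R,10S)-10-methyl-1-oxobicyclo[5.3.0]dec-7-yl]but-2-enoate | O=C1CCCC[C@H]2[C@H](/C(C)=C/C(=O)OC)CC[C@]12C
F4 | step 8 | (2E)-3-[(1S,6S,7R,10S)-1-hydroxy-10-methylbicyclo[5.3.0]dec-7-yl]but-2-en-1-ol | O[C@H]1CCCC[C@H]2[C@H](/C(C)=C/CO)CC[C@]12C
F5 | step 8 | (2E)-3-[(1S,6S,7R,10S)-1-hydroxy-10-methylbicyclo[5.3.0]dec-7-yl]but-2-enal | O[C@H]1CCCC[C@H]2[C@H](/C(C)=C/C=O)CC[C@]12C
F6 | step 8 | methyl (2E,4E)-5-[(1S,6S,7R,10S)-1-hydroxy-10-methylbicyclo[5.3.0]dec-7-yl]hexa-2,4-dienoate | O[C@H]1CCCC[C@H]2[C@H](/C(C)=C/C=C/C(=O)OC)CC[C@]12C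
F7 | step 13 | methyl (2E,4E)-5-[(2R,3R,6S,7R,10S)-2,3-epoxy-3,10-dimethyl-1-oxobicyclo[5.3.0]dec-7-yl]hexa-2,4-dienoate | O=C1[C@@H]2O[C@]2(C)CC[C@H]2[C@H](/C(C)=C/C=C/C(=O)OC)CC[C@]12C
F8 | step 16 | (3E,5E)-6-[(1R,6S,7R,10S)-1-hydroxy-3,10-dimethylbicyclo[5.3.0]dec-2-en-7-yl]-2-methylhepta-3,5-dien-2-ol | O[C@@H]1C=C(C)CC[C@H]2[C@H](/C(C)=C/C=C/C(C)(C)O)CC[C@]12C
A1 | alternative 1 | trans-hydroazulene with C1 triethylsilyl ether, C2=C3 methyl olefin and C7 tert-butyldimethylsilyl ether | CC[Si](CC)(CC)O[C@@H]1C=C(C)CC[C@H]2[C@H](O[Si](C)(C)C(C)(C)C)CC[C@]12C
A2 | alternative 1 | cyclopentane precursor with C6 vinyl group and (Z)-iodoalkene chain on C10 | CC[Si](CC)(CC)O[C@H](/C=C(/C)I)[C@@]1(C)CC[C@@H](O[Si](C)(C)C(C)(C)C)[C@@H]1C=C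
A3 | alternative 2 | trans-hydroazulen-8-one with C1 silyl ether and C7 isopropenyl group | CC(C)(C)[Si](C)(C)O[C@@H]1CCCC[C@H]2[C@H](C(C)=C)C(=O)C[C@]12C
A4 | alternative 2 | cycloheptane diazoketone precursor with tertiary C10–H | CC(C)(C)[Si](C)(C)O[C@@H]1CCCC[C@@H]([C@H](C(C)=C)C(=O)C=[N+]=[N-])[C@H]1C
A5 | alternative 3 | C1-boryl bicyclo[5.3.0]deca-2,5-diene with C7 ketal | CC1(C)OB(OC1(C)C)[C@@H]2C=C(C)CC=C3[C@H](C4(C)OCCO4)CC[C@]23C
A6 | alternative 3 | cis-1,2-dialkenylcyclopropane precursor | CC1(C)OB(OC1(C)C)/C=C/[C@@]2(C)C[C@H]2C3=C(C)CC[C@H]3C4(C)OCCO4
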